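**Strategy.** Ring A of dehydroabietic acid already holds C4, C5, C10 and the C18 oxygen of the labdane half (labdane numbering). Its arene is cut away so that C8 and C9 remain as carboxyl carbons, which become a C8≡C17 alkyne and a C9=C11 vinyl group, trans-diequatorial on ring A. The key step is an iodine-atom-transfer radical addition–cyclization: an acetonyl radical (C12, C13, C16) adds to C11, the C9 radical closes ring B 6-exo-dig onto C8, and the vinyl radical ends as the C8=C17 methylene. One operation thus joins C11–C12 and C8–C9, sets C9 and leaves the C13 ketone for olefination; esterification with a separately made hydroxy acid completes the target.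

Key step: step 9

Remark (assumption): in steps 12 and 15 the antipode of the chiral ligand is defined by the product configuration stated; the sense of induction is assumed to follow the established facial models of these ligand classes.

**Route**

Step 1
Reactants: 1 dehydroabietic acid
Product: 2 methyl dehydroabietate
Conditions: MeI, K2CO3, DMF, rt
Reagents that add atoms: iodomethane CI
Why: SN2 O-methylation of the carboxylate marks C18 as an ester, so that C18 and C9 stay different once the arene is removed (the free seco-triacid would be meso).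

Step 2
Reactants: 2 methyl dehydroabietate
Product: 3 (1S,2R,3R)-2-(2-carboxyethyl)-3-(methoxycarbonyl)-1,3-dimethylcyclohexane-1-carboxylic acid
Conditions: RuCl3·xH2O (5 mol %), NaIO4 (excess), CCl4/MeCN/H2O, rt
Reagents that add atoms: sodium periodate [Na+].[O-]I(=O)(=O)=O; water O
Why: RuO4 formed in situ degrades the electron-rich trialkylbenzene ring (oxidative arene cleavage) and leaves the two ring-fusion carbons C8 and C9 as carboxylic acids, with C4, C5 and C10 untouched.

Step 3
Reactants: 3 seco-diacid
Product: 4 (1S,2R,3R)-3-(methoxycarbonyl)-2-(3-methoxy-3-oxopropyl)-1,3-dimethylcyclohexane-1-carboxylic acid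
Conditions: MeOH, AcCl (5 mol %), rt
Reagents that add atoms: methanol CO
Why: Fischer esterification under mild HCl catalysis should take only the unhindered propanoic acid (C8), because the acid on quaternary C10 is too hindered to esterify at room temperature.

Step 4
Reactants: 4 mono-acid diester
Product: 5 methyl (1R,2R,3S)-3-(hydroxymethyl)-2-(3-methoxy-3-oxopropyl)-1,3-dimethylcyclohexane-1-carboxylate
Conditions: BH3·SMe2, THF, 0 °C to rt; then MeOH, aqueous work-up
Reagents that add atoms: none
Why: Borane reduces a free carboxylic acid (through the acyloxyborane) far faster than methyl esters, so only C9 is taken to the neopentyl alcohol.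

Step 5
Reactants: 5 hydroxy diester
Product: 6 methyl (1R,2R,3S)-3-formyl-2-(3-methoxy-3-oxopropyl)-1,3-dimethylcyclohexane-1-carboxylate
Conditions: Dess–Martin periodinane, NaHCO3, CH2Cl2, rt
Reagents that add atoms: none
Why: Dess–Martin oxidation under buffered conditions stops at the aldehyde, which has no α-hydrogen and cannot epimerise.

Step 6
Reactants: 6 aldehyde diester
Product: 7 methyl (1R,2R,3R)-3-ethenyl-2-(3-methoxy-3-oxopropyl)-1,3-dimethylcyclohexane-1-carboxylate
Conditions: Ph3PCH3Br, KOtBu, THF, 0 °C to rt
Reagents that add atoms: methyltriphenylphosphonium bromide C[P+](c1ccccc1)(c1ccccc1)c1ccccc1.[Br-]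
Why: Wittig methylenation of the hindered, non-enolisable aldehyde installs the C9=C11 vinyl group, and the ylide should leave the esters alone at 0 °C.

Step 7
Reactants: 7 vinyl diester
Product: 9 methyl (1R,2R,3R)-2-(but-3-yn-1-yl)-3-ethenyl-1,3-dimethylcyclohexane-1-carboxylate, via aldehyde 8 (not isolated)
Conditions: DIBAL-H (i-Bu2AlH, 1.1 equiv), CH2Cl2, −78 °C; then MeOH, K2CO3, dimethyl (1-diazo-2-oxopropyl)phosphonate, −78 °C to rt
Reagents that add atoms: dimethyl (1-diazo-2-oxopropyl)phosphonate COP(=O)(OC)C(=[N+]=[N-])C(C)=O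
Why: DIBAL-H at −78 °C should reduce only the unhindered C8 ester to the aldehyde stage (the C18 ester on quaternary C4 is shielded), and the Ohira–Bestmann reagent (Seyferth–Gilbert homologation) converts that aldehyde in the same flask into the C8≡C17 alkyne.

Step 8
Reactants: 9 enyne ester
Product: 10 [(1R,2R,3R)-2-(but-3-yn-1-yl)-3-ethenyl-1,3-dimethylcyclohexyl]methanol
Conditions: LiAlH4, THF, 0 °C to reflux
Reagents that add atoms: none
Why: Hydride reduction of the hindered C18 ester gives the primary alcohol, while the isolated alkene and terminal alkyne are inert to LiAlH4 under these conditions.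

Step 9
Reactants: 10 enynol
Product: 12 18-hydroxy-14,15-dinorlabd-8(17)-en-13-one, via vinyl iodide 11 (not isolated)
Conditions: ICH2COCH3 (3 equiv, from ClCH2COCH3 and NaI in acetone), (Bu3Sn)2 (10 mol %), hν (sunlamp), benzene, 80 °C; then evaporation of volatiles, Bu3SnH, AIBN (cat.), benzene, 80 °C
Reagents that add atoms: iodoacetone CC(=O)CI, made from chloroacetone CC(=O)CCl and sodium iodide [Na+].[I-]
Why: Stannyl radicals abstract iodine from iodoacetone, the electrophilic acetonyl radical (C12, C13, C16) adds to the unhindered terminus C11 of the C9=C11 vinyl group, the secondary C9 radical (directly or after reversible iodine transfer) attacks C8 of the C8≡C17 alkyne, the C17 vinyl radical takes iodine from iodoacetone to carry the chain, and Bu3SnH then replaces the vinylic (and any α-keto) iodine by hydrogen. The closest known reaction type is the Kharasch-type iodine-atom-transfer radical addition–cyclization of enynes with α-iodocarbonyl compounds, followed by tin hydride dehalogenation. Ring B closes in the 6-exo-dig mode, attack at the terminal C17 (7-endo) being disfavoured. The trans ring fusion is already built into the substrate, because the C5 and C10 tethers are trans-diequatorial on ring A and only a trans-decalin can form. C9 is set in a chair-like transition state with the C11 chain pseudo-equatorial, away from the axial hydrogens at C5 and C7, which should give the 9α-H (9S) configuration. The step needs alkene-over-alkyne selectivity in the intermolecular addition and ring closure before quenching; the first rests on the faster addition of electrophilic radicals to a monosubstituted alkene, the second on the absence of any hydrogen donor in the atom-transfer stage, where a prematurely iodinated C9 is re-activated.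

Step 10
Reactants: 12 hydroxy ketone
Product: 13 methyl (13E)-18-hydroxylabda-8(17),13-dien-15-oate
Conditions: (MeO)2P(O)CH2CO2Me, NaH, THF, 0 °C; then 12, reflux; chromatographic removal of the minor 13Z isomer
Reagents that add atoms: trimethyl phosphonoacetate COC(=O)CP(=O)(OC)OC
Why: Horner–Wadsworth–Emmons olefination of the methyl ketone with the pre-formed sodium phosphonate (too weak a base to deprotonate the free alcohol) should favour the E alkene, in which the ester lies trans to the larger C12 chain.

Step 11
Reactants: 14 geranyl bromide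
Product: 15 (4E)-5,9-dimethyldeca-4,8-dienoic acid
Conditions: AcOH, LDA (LiN(i-Pr)2, 2.2 equiv), THF/DMPU, 0 °C; then 14, 0 °C to rt; aqueous HCl work-up
Reagents that add atoms: acetic acid CC(=O)O
Why: SN2 alkylation of the acetic acid dianion at the primary allylic bromide (carboxylic acid dianion alkylation) adds the two-carbon acid unit and keeps the E alkene.

Step 12
Reactants: 15 dienoic acid
Product: 16 (4aR,8aR)-5,5,8a-trimethyloctahydro-2H-chromen-2-one
Conditions: 2'-(2-fluorobenzyloxy)-1,1'-binaphthalen-2-ol·SnCl4 (1.2 equiv, antipode chosen for the 4aR,8aR series), toluene, −78 °C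
Reagents that add atoms: none
Why: Enantioselective proton-initiated polyene cyclization with a Lewis acid-assisted chiral Brønsted acid: face-selective protonation of the terminal alkene, chair-like anti addition across the E C4=C5 alkene and capture of the cation by the carboxyl oxygen give the lactone, whose trans ring fusion follows from the E geometry and whose absolute configuration comes from the chiral proton source.

Step 13
Reactants: 16 lactone
Product: 17 (4aR,8aR)-5,5,8a-trimethyloctahydro-2H-chromen-2-ol (anomer mixture)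
Conditions: DIBAL-H (i-Bu2AlH, 1.1 equiv), CH2Cl2, −78 °C
Reagents that add atoms: none
Why: DIBAL-H half-reduction of the δ-lactone stops at the aluminium lactolate at −78 °C and gives the lactol on work-up.

Step 14
Reactants: 17 lactol
Product: 18 methyl (2E)-5-[(1R,2R)-2-hydroxy-2,6,6-trimethylcyclohexyl]pent-2-enoate
Conditions: Ph3P=CHCO2Me, toluene, 80 °C
Reagents that add atoms: methyl (triphenyl-λ5-phosphanylidene)acetate COC(=O)C=P(c1ccccc1)(c1ccccc1)c1ccccc1
Why: Wittig reaction of the open hydroxy-aldehyde form with the stabilised ylide should give the E enoate, and the hindered tertiary alcohol is not expected to add back (oxa-Michael) under neutral conditions.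

Step 15
Reactants: 18 hydroxy enoate
Product: 19 methyl (3S)-5-[(1R,2R)-2-hydroxy-2,6,6-trimethylcyclohexyl]-3-methylpentanoate
Conditions: MeMgBr (2.5 equiv), copper iodide CuI (2 mol %), Tol-BINAP (3 mol %, antipode chosen for 3S), t-BuOMe, −40 °C; aqueous NH4Cl
Reagents that add atoms: methylmagnesium bromide C[Mg]Br
Why: Copper-catalysed asymmetric conjugate addition of a Grignard reagent to an E enoate, in which the ligand controls the face of methyl transfer and sets C3 as S independently of the remote ring stereocentres; the first equivalent of MeMgBr only deprotonates the tertiary alcohol.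

Step 16
Reactants: 19 methyl ester
Product: 20 (3S)-5-[(1R,2R)-2-hydroxy-2,6,6-trimethylcyclohexyl]-3-methylpentanoic acid
Conditions: LiOH, THF/MeOH/H2O, rt; then cold dilute HCl to pH 3
Reagents that add atoms: lithium hydroxide [Li+].[OH-]
Why: Saponification of the unhindered methyl ester, with mild acidification so that the tertiary alcohol is not dehydrated.

Step 17
Reactants: 13 methyl (13E)-18-hydroxylabda-8(17),13-dien-15-oate; 20 hydroxy acid
Product: 21 target ester
Conditions: DCC, DMAP (0.3 equiv), CH2Cl2, 0 °C to rt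
Reagents that add atoms: none
Why: Steglich esterification, in which the DCC-activated acid acylates the primary C18 alcohol under DMAP catalysis while the very hindered tertiary alcohol of 20 does not compete; no stereocentre is involved.

**Compound list**

1 | dehydroabietic acid, (1R,4aS,10aR)-1,4a-dimethyl-7-(propan-2-yl)-1,2,3,4,4a,9,10,10a-octahydrophenanthrene-1-carboxylic acid | CC(C)c1ccc2c(c1)CC[C@H]1[C@](C)(C(=O)O)CCC[C@]21C | starting material
2 | methyl dehydroabietate | CC(C)c1ccc2c(c1)CC[C@H]1[C@](C)(C(=O)OC)CCC[C@]21C | intermediate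
3 | (1S,2R,3R)-2-(2-carboxyethyl)-3-(methoxycarbonyl)-1,3-dimethylcyclohexane-1-carboxylic acid | OC(=O)CC[C@H]1[C@](C)(C(=O)OC)CCC[C@]1(C)C(=O)O | intermediate
4 | (1S,2R,3R)-3-(methoxycarbonyl)-2-(3-methoxy-3-oxopropyl)-1,3-dimethylcyclohexane-1-carboxylic acid | COC(=O)CC[C@H]1[C@](C)(C(=O)OC)CCC[C@]1(C)C(=O)O | intermediate
5 | methyl (1R,2R,3S)-3-(hydroxymethyl)-2-(3-methoxy-3-oxopropyl)-1,3-dimethylcyclohexane-1-carboxylate | COC(=O)CC[C@H]1[C@](C)(C(=O)OC)CCC[C@]1(C)CO | intermediate
6 | methyl (1R,2R,3S)-3-formyl-2-(3-methoxy-3-oxopropyl)-1,3-dimethylcyclohexane-1-carboxylate | COC(=O)CC[C@H]1[C@](C)(C(=O)OC)CCC[C@]1(C)C=O | intermediate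
7 | methyl (1R,2R,3R)-3-ethenyl-2-(3-methoxy-3-oxopropyl)-1,3-dimethylcyclohexane-1-carboxylate | COC(=O)CC[C@H]1[C@](C)(C(=O)OC)CCC[C@]1(C)C=C | intermediate
8 | methyl (1R,2R,3R)-3-ethenyl-1,3-dimethyl-2-(3-oxopropyl)cyclohexane-1-carboxylate | O=CCC[C@H]1[C@](C)(C(=O)OC)CCC[C@]1(C)C=C | intermediate
9 | methyl (1R,2R,3R)-2-(but-3-yn-1-yl)-3-ethenyl-1,3-dimethylcyclohexane-1-carboxylate | C#CCC[C@H]1[C@](C)(C(=O)OC)CCC[C@]1(C)C=C | intermediate
10 | [(1R,2R,3R)-2-(but-3-yn-1-yl)-3-ethenyl-1,3-dimethylcyclohexyl]methanol | C#CCC[C@H]1[C@](C)(CO)CCC[C@]1(C)C=C | intermediate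
11 | 18-hydroxy-17-iodo-14,15-dinorlabd-8(17)-en-13-one (both C8=C17 geometries) | IC=C1CC[C@H]2[C@](C)(CO)CCC[C@]2(C)[C@H]1CCC(C)=O | intermediate
12 | 18-hydroxy-14,15-dinorlabd-8(17)-en-13-one, 4-[(1S,4aR,5R,8aR)-5-(hydroxymethyl)-5,8a-dimethyl-2-methylidenedecahydronaphthalen-1-yl]butan-2-one | C=C1CC[C@H]2[C@](C)(CO)CCC[C@]2(C)[C@H]1CCC(C)=O | intermediate
13 | methyl (13E)-18-hydroxylabda-8(17),13-dien-15-oate | C=C1CC[C@H]2[C@](C)(CO)CCC[C@]2(C)[C@H]1CC/C(C)=C/C(=O)OC | intermediate
14 | geranyl bromide, (2E)-1-bromo-3,7-dimethylocta-2,6-diene | CC(C)=CCC/C(C)=C/CBr | starting material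
15 | (4E)-5,9-dimethyldeca-4,8-dienoic acid | CC(C)=CCC/C(C)=C/CCC(=O)O | intermediate
16 | (4aR,8aR)-5,5,8a-trimethyloctahydro-2H-chromen-2-one (trans-fused) | O=C1CC[C@@H]2C(C)(C)CCC[C@@]2(C)O1 | intermediate
17 | (4aR,8aR)-5,5,8a-trimethyloctahydro-2H-chromen-2-ol (anomer mixture) | OC1CC[C@@H]2C(C)(C)CCC[C@@]2(C)O1 | intermediate
18 | methyl (2E)-5-[(1R,2R)-2-hydroxy-2,6,6-trimethylcyclohexyl]pent-2-enoate | COC(=O)/C=C/CC[C@@H]1C(C)(C)CCC[C@@]1(C)O | intermediate
19 | methyl (3S)-5-[(1R,2R)-2-hydroxy-2,6,6-trimethylcyclohexyl]-3-methylpentanoate | COC(=O)C[C@@H](C)CC[C@@H]1C(C)(C)CCC[C@@]1(C)O | intermediate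
20 | (3S)-5-[(1R,2R)-2-hydroxy-2,6,6-trimethylcyclohexyl]-3-methylpentanoic acid | OC(=O)C[C@@H](C)CC[C@@H]1C(C)(C)CCC[C@@]1(C)O | intermediate
21 | methyl (13E)-18-{[(3S)-5-[(1R,2R)-2-hydroxy-2,6,6-trimethylcyclohexyl]-3-methylpentanoyl]oxy}labda-8(17),13-dien-15-oate | C=C1CC[C@H]2[C@](C)(COC(=O)C[C@@H](C)CC[C@@H]3C(C)(C)CCC[C@@]3(C)O)CCC[C@]2(C)[C@H]1CC/C(C)=C/C(=O)OC | target

**Step count**

Total steps: 17. Longest linear sequence: 11 steps (steps 1 to 10, then step 17).

**Steps most likely to fail**

1. Step 9. The acetonyl radical may add to the alkyne instead of the vinyl group, the C9 radical may be quenched before ring closure, or the facial selectivity at C9 may be poor. Fallback: setting out from aldehyde 6, a Wittig reaction with the ylide from [2-(2-methyl-1,3-dioxolan-2-yl)ethyl]triphenylphosphonium bromide (KN(SiMe3)2, THF, −78 °C) would give the Z-alkene ketal diester F1, which already carries C11 to C13 and C16. DIBAL-H followed by the Ohira–Bestmann reagent, as in step 7, would lead through the aldehyde F2 to the 1,7-enyne F3. A palladium-catalysed reductive enyne cyclization (Pd2(dba)3·CHCl3 as the source of zerovalent palladium, P(o-tol)3, AcOH, Et3SiH, toluene) would then form C8–C9 by hydropalladation of the alkyne, 6-exo carbopalladation of the alkene and silane reduction of the C11–Pd bond, giving the bicyclic ketal ester F4. LiAlH4 would give the ketal alcohol F5, and aqueous HCl in acetone would release ketone 12, where the route is rejoined.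

2. Step 2. Benzylic oxidation at C7 may compete with arene cleavage and lead to loss of C8, or the cleavage may stop short of the diacid. Fallback: setting out from acid 1, Birch reduction (Li, liquid NH3, t-BuOH, THF) would give the 8,12-diene acid F6, and MeI/K2CO3 its methyl ester F7. Ozonolysis (O3, CH2Cl2/MeOH, −78 °C; then H2O2, HCO2H, warming) would cut both C8=C9 and C12=C13 and, after decarboxylation of the β-keto acid, give the triketone F8. Haloform cleavage (NaOBr, dioxane/H2O, 0 °C) would turn the C9 acetyl group and the C8 β-diketone into the two carboxylic acids of 3, where the route is rejoined.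

3. Step 12. Enantiofacial control of the protonation may be insufficient, or proton loss may compete with lactone capture. Fallback: setting out from acid 15, cyclization with an achiral acid (SnCl4, CH2Cl2, −78 °C) would give the trans-lactone as the racemate, that is 16 together with its mirror image F9. Preparative chromatography on a chiral stationary phase (supercritical CO2/MeOH) would remove F9 and return to 16.

**Further compounds**

F1 | step 9 | methyl (1R,2R,3R)-2-(3-methoxy-3-oxopropyl)-1,3-dimethyl-3-[(1Z)-3-(2-methyl-1,3-dioxolan-2-yl)prop-1-en-1-yl]cyclohexane-1-carboxylate | COC(=O)CC[C@H]1[C@](C)(C(=O)OC)CCC[C@]1(C)/C=C\CC1(C)OCCO1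
F2 | step 9 | methyl (1R,2R,3R)-1,3-dimethyl-3-[(1Z)-3-(2-methyl-1,3-dioxolan-2-yl)prop-1-en-1-yl]-2-(3-oxopropyl)cyclohexane-1-carboxylate | O=CCC[C@H]1[C@](C)(C(=O)OC)CCC[C@]1(C)/C=C\CC1(C)OCCO1
F3 | step 9 | methyl (1R,2R,3R)-2-(but-3-yn-1-yl)-1,3-dimethyl-3-[(1Z)-3-(2-methyl-1,3-dioxolan-2-yl)prop-1-en-1-yl]cyclohexane-1-carboxylate | C#CCC[C@H]1[C@](C)(C(=O)OC)CCC[C@]1(C)/C=C\CC1(C)OCCO1
F4 | step 9 | methyl 13,13-(ethylenedioxy)-14,15-dinorlabd-8(17)-en-18-oate | C=C1CC[C@H]2[C@](C)(C(=O)OC)CCC[C@]2(C)[C@H]1CCC1(C)OCCO1
F5 | step 9 | 13,13-(ethylenedioxy)-14,15-dinorlabd-8(17)-en-18-ol | C=C1CC[C@H]2[C@](C)(CO)CCC[C@]2(C)[C@H]1CCC1(C)OCCO1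
F6 | step 2 | abieta-8,12-dien-18-oic acid | CC(C)C1=CCC2=C(C1)CC[C@H]1[C@](C)(C(=O)O)CCC[C@]21C
F7 | step 2 | methyl abieta-8,12-dien-18-oate | CC(C)C1=CCC2=C(C1)CC[C@H]1[C@](C)(C(=O)OC)CCC[C@]21C
F8 | step 2 | methyl (1R,2R,3S)-3-acetyl-1,3-dimethyl-2-(6-methyl-3,5-dioxoheptyl)cyclohexane-1-carboxylate | CC(C)C(=O)CC(=O)CC[C@H]1[C@](C)(C(=O)OC)CCC[C@]1(C)C(C)=O
F9 | step 12 | (4aS,8aS)-5,5,8a-trimethyloctahydro-2H-chromen-2-one (mirror image of 16) | O=C1CC[C@H]2C(C)(C)CCC[C@]2(C)O1
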